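**Retrosynthetic overview**
1. Oxirane last: target 23 ⇐ reagent-controlled Shi epoxidation of the C3=C4 alkene of macrocyclic triene lactone 22.
2. 14-Membered ring and cis-γ-lactone formed together: 22 ⇐ C1–C14 bond by one-pot organocatalytic α-aminoxylation (C13) and indium macro-Barbier/lactonisation of open-chain aldehyde–allyl chloride 18.
3. 18 ⇐ dialdehyde 14: Morita–Baylis–Hillman on the saturated aldehyde (east end), iminium transfer hydrogenation of the enal as a latent aldehyde (C12), then allylic chloride.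
4. 14 ⇐ Z-Wittig (C6=C7) of epoxy aldehyde 3 with ylide 11, then hydride opening of the epoxide to the C8 tertiary alcohol.
5. 3 ⇐ geranyl acetate (SeO2, then organocatalytic epoxidation as the first stereocentre); 11 ⇐ TBS-protected but-3-yn-1-ol (Zr-carboalumination, oxirane).

Locants C1–C14 follow the ring: C1 = ring CH carrying the acrylate carbon, C3/C4 = oxirane (4-methyl), C6=C7 = Z-alkene, C8 = tertiary carbinol, C12 = CH–CH3, C13 = CHOH, C14 = lactone O–CH.

Assumption: where the sense of induction of a named organocatalyst is not certain for this substrate, the catalyst antipode (or pseudo-enantiomer) that gives the drawn configuration is the one meant.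

**Step 1**
Reactants: 1 geranyl acetate
Product: 2 (2E,6E)-3,7-dimethyl-8-oxoocta-2,6-dien-1-yl acetate
Conditions: SeO2 (1.1 equiv), 95% EtOH, reflux
Reagents that add atoms: selenium dioxide O=[Se]=O
Why: Riley allylic oxidation (ene, then [2,3]-shift) attacks the E-methyl of the electron-rich terminal trisubstituted alkene, not the acetate-deactivated one, and gives the (E)-enal directly in moderate yield; no stereocentre.

**Step 2**
Reactants: 2
Product: 3 (2E)-5-[(2R,3S)-3-formyl-3-methyloxiran-2-yl]-3-methylpent-2-en-1-yl acetate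
Conditions: 9-amino(9-deoxy)epiquinidine (10 mol%), (S)-TRIP (20 mol%), 50% aq H2O2 (1.5 equiv), THF, 50 °C
Reagents that add atoms: hydrogen peroxide OO
Why: Iminium-activated nucleophilic (Weitz–Scheffer-type) epoxidation of an α-branched enal, in which the chiral amine/phosphate ion pair directs hydroperoxide to one enal face and so sets quaternary C8 (S) and C9 (R) as the first stereocentres, while the isolated alkene is inert to H2O2.

**Step 3**
Reactants: 4 4-[(tert-butyldimethylsilyl)oxy]but-1-yne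
Product: 7 (3E)-6-[(tert-butyldimethylsilyl)oxy]-4-methylhex-3-en-1-ol, via alkenyldimethylalane 5 (not isolated), via lithium alkenylalanate 6 (not isolated)
Conditions: Me3Al (2 equiv), Cp2ZrCl2 (20 mol%), CH2Cl2, 0 °C → rt; volatiles removed; n-BuLi, THF, −78 °C; oxirane, −78 → 0 °C; aq Rochelle salt
Reagents that add atoms: trimethylaluminium C[Al](C)C; oxirane C1CO1
Why: Negishi Zr-catalysed syn-carboalumination fixes the E-trisubstituted C3=C4 alkene regio- and stereospecifically, and the derived alanate opens oxirane with retention of alkene geometry; no stereocentre.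

**Step 4**
Reactants: 7
Product: 8 (3E)-6-[(tert-butyldimethylsilyl)oxy]-4-methylhex-3-en-1-yl pivalate
Conditions: PivCl (1.2 equiv), pyridine, DMAP (cat.), CH2Cl2, 0 °C → rt
Reagents that add atoms: pivaloyl chloride CC(C)(C)C(=O)Cl
Why: Standard acylation; the pivalate has no α-hydrogen, survives the ylide chemistry and is removed for free by the hydride in step 8.

**Step 5**
Reactants: 8
Product: 9 (3E)-6-bromo-4-methylhex-3-en-1-yl pivalate
Conditions: Ph3PBr2 (1.3 equiv), CH2Cl2, 0 °C → rt
Reagents that add atoms: dibromotriphenylphosphorane BrP(Br)(c1ccccc1)(c1ccccc1)c1ccccc1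
Why: Direct silyl ether to bromide conversion (Appel-type) through the alkoxyphosphonium salt and SN2 by bromide at the primary carbon; ester and alkene are untouched.

**Step 6**
Reactants: 9
Product: 10 [(3E)-3-methyl-6-(pivaloyloxy)hex-3-en-1-yl]triphenylphosphonium bromide
Conditions: PPh3 (1.2 equiv), MeCN, reflux, 36 h
Reagents that add atoms: triphenylphosphine c1ccc(cc1)P(c1ccccc1)c1ccccc1
Why: SN2 quaternisation of a primary homoallylic bromide, the usual entry to skipped-diene Wittig salts.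

**Step 7**
Reactants: 10 [(3E)-3-methyl-6-(pivaloyloxy)hex-3-en-1-yl]triphenylphosphonium bromide; 3 (2E)-5-[(2R,3S)-3-formyl-3-methyloxiran-2-yl]-3-methylpent-2-en-1-yl acetate
Product: 12 (2E)-3-methyl-5-{(2R,3R)-3-methyl-3-[(1Z,4E)-4-methyl-7-(pivaloyloxy)hepta-1,4-dien-1-yl]oxiran-2-yl}pent-2-en-1-yl acetate, via phosphonium ylide 11 (not isolated)
Conditions: KHMDS (1.0 equiv), THF, −78 °C; then 3, −78 → 0 °C
Reagents that add atoms: none
Why: Salt-free Wittig olefination of a non-stabilised ylide with an α-quaternary aldehyde gives the Z-C6=C7 alkene through the kinetic cis-oxaphosphetane, with epoxide, esters and both stereocentres untouched at −78 °C.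

**Step 8**
Reactants: 12
Product: 13 (2E,7S,8Z,11E)-3,7,11-trimethyltetradeca-2,8,11-triene-1,7,14-triol
Conditions: LiEt3BH (6 equiv), THF, 0 °C → rt; H2O work-up
Reagents that add atoms: none
Why: SN2 hydride opening of the trisubstituted epoxide at the less hindered C9 leaves the C8–O bond intact, so the tertiary alcohol keeps the C8 configuration set in step 2, and the same reagent reductively removes acetate and pivalate.

**Step 9**
Reactants: 13
Product: 14 (2E,7S,8Z,11E)-7-hydroxy-3,7,11-trimethyltetradeca-2,8,11-trienedial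
Conditions: Dess–Martin periodinane (2.4 equiv), NaHCO3, CH2Cl2, 0 °C → rt; used at once
Reagents that add atoms: none
Why: Dess–Martin oxidation takes both primary alcohols to aldehydes under buffered, non-acidic conditions and cannot oxidise the tertiary allylic alcohol; this gives one reactive aldehyde (C1) and one latent aldehyde (the C14 enal).

**Step 10**
Reactants: 14 (2E,7S,8Z,11E)-7-hydroxy-3,7,11-trimethyltetradeca-2,8,11-trienedial; 15 methyl acrylate
Product: 16 methyl (5E,8Z,10S,14E)-3,10-dihydroxy-6,10,14-trimethyl-2-methylidene-16-oxohexadeca-5,8,14-trienoate (1:1 epimers at C3)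
Conditions: DABCO (1.0 equiv), methyl acrylate (5 equiv), 1,4-dioxane/H2O 1:1, rt
Reagents that add atoms: none
Why: Morita–Baylis–Hillman reaction, in which only the unhindered saturated aldehyde is electrophilic enough and the β,β-disubstituted enal is inert; the new carbinol centre forms unselectively but is erased in step 12.

**Step 11**
Reactants: 16
Product: 17 methyl (5E,8Z,10S,14S)-3,10-dihydroxy-6,10,14-trimethyl-2-methylidene-16-oxohexadeca-5,8-dienoate (1:1 epimers at C3)
Conditions: (S)-2-tert-butyl-3-methylimidazolidin-4-one·Cl3CCO2H (20 mol%), Hantzsch ester (1.2 equiv), CHCl3, −30 °C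
Reagents that add atoms: none
Why: Iminium-catalysed transfer hydrogenation of a β,β-disubstituted enal (E/Z-convergent), in which the Hantzsch ester delivers hydride to one face of the iminium ion and sets C12 (S) under catalyst control, while the acrylate is not activated and stays.

**Step 12**
Reactants: 17
Product: 18 methyl (2Z,5E,8Z,10S,14S)-2-(chloromethyl)-10-hydroxy-6,10,14-trimethyl-16-oxohexadeca-2,5,8-trienoate
Conditions: MsCl (1.15 equiv), Et3N (1.5 equiv), CH2Cl2, −20 → 0 °C
Reagents that add atoms: methanesulfonyl chloride CS(=O)(=O)Cl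
Why: Mesylation of the secondary Baylis–Hillman alcohol and SN2′ return of chloride give the thermodynamic (Z)-2-(chloromethyl)enoate (chain cis to CH2Cl), removing the C1 carbinol centre; the hindered tertiary alcohol does not react with a slight excess of reagent, and the chloride is dormant enough for the amine catalysis that follows.

**Step 13**
Reactants: 18
Product: 22 (1S,3E,6Z,8S,12S,13R,14R)-8,13-dihydroxycembra-3,6,15(17)-trien-16,14-olide, via α-anilinooxy aldehyde 19 (not isolated), via macrocyclic hydroxy ester 20 (not isolated), via anilinooxy lactone 21 (not isolated)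
Conditions: (i) L-proline (20 mol%), PhNO (1.0 equiv), CHCl3, 4 °C; (ii) syringe pump into In powder (4 equiv), NaI (0.2 equiv), THF/aq NH4Cl 3:1, rt, 2 mM; (iii) AcOH, Zn dust, rt
Reagents that add atoms: nitrosobenzene O=Nc1ccccc1
Why: Proposed new method: a telescoped enamine α-aminoxylation and indium-mediated macrocyclising Barbier allylation–lactonisation, in which L-proline directs O-attack of PhN=O on the enamine to set 13R (syn to the C12 methyl), the (Z)-allylindium formed from the 2-(chloromethyl)enoate then adds through its γ-carbon (C1) to the indium-chelated α-oxy aldehyde in a chair transition state anti to the C12 branch (14R, 13,14-syn) with the Z-allyl geometry giving the 1,14-syn adduct, so the γ-hydroxy ester closes to the cis-lactone in AcOH and Zn cuts the N–O bond; the closest known reaction types are the tandem proline α-aminoxylation/indium allylation with allyl bromide, the aqueous indium addition of (Z)-2-(halomethyl)alk-2-enoates to α-oxy aldehydes under chelation control, and CrCl2-mediated macrocyclisation of ω-formyl 2-(bromomethyl)acrylates.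

**Step 14**
Reactants: 22
Product: 23 (1S,3R,4R,6Z,8S,12S,13R,14R)-3,4-epoxy-8,13-dihydroxycembra-6,15(17)-dien-16,14-olide (CNP0304380.1)
Conditions: D-fructose-derived Shi ketone (30 mol%), Oxone, K2CO3, Bu4NHSO4 (cat.), MeCN/DMM/aq borate–EDTA buffer, 0 °C, 1–2 h
Reagents that add atoms: Oxone (potassium peroxymonosulfate) [K+].[O-]S(=O)(=O)OO
Why: Shi epoxidation, in which the chiral dioxirane transfers oxygen through a spiro transition state to the only electron-rich E-trisubstituted alkene and gives the 3R,4R oxirane under reagent control (the E-alkene of a 14-ring can present either face), while the Z-disubstituted alkene and the α-methylene lactone are poor substrates.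

**Compound list**
1 | geranyl acetate | CC(C)=CCC/C(C)=C/COC(C)=O | starting material
2 | (2E,6E)-3,7-dimethyl-8-oxoocta-2,6-dien-1-yl acetate | O=C/C(C)=C/CC/C(C)=C/COC(C)=O | intermediate
3 | (2E)-5-[(2R,3S)-3-formyl-3-methyloxiran-2-yl]-3-methylpent-2-en-1-yl acetate | O=C[C@@]1(C)O[C@@H]1CC/C(C)=C/COC(C)=O | intermediate
4 | 4-[(tert-butyldimethylsilyl)oxy]but-1-yne | C#CCCO[Si](C)(C)C(C)(C)C | starting material
5 | (E)-{4-[(tert-butyldimethylsilyl)oxy]-2-methylbut-1-en-1-yl}dimethylalane | C[Al](C)/C=C(\C)CCO[Si](C)(C)C(C)(C)C | intermediate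
6 | lithium butyl{(E)-4-[(tert-butyldimethylsilyl)oxy]-2-methylbut-1-en-1-yl}dimethylaluminate | [Li+].CCCC[Al-](C)(C)/C=C(\C)CCO[Si](C)(C)C(C)(C)C | intermediate
7 | (3E)-6-[(tert-butyldimethylsilyl)oxy]-4-methylhex-3-en-1-ol | OCC/C=C(C)/CCO[Si](C)(C)C(C)(C)C | intermediate
8 | (3E)-6-[(tert-butyldimethylsilyl)oxy]-4-methylhex-3-en-1-yl pivalate | CC(C)(C)C(=O)OCC/C=C(C)/CCO[Si](C)(C)C(C)(C)C | intermediate
9 | (3E)-6-bromo-4-methylhex-3-en-1-yl pivalate | CC(C)(C)C(=O)OCC/C=C(C)/CCBr | intermediate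
10 | [(3E)-3-methyl-6-(pivaloyloxy)hex-3-en-1-yl]triphenylphosphonium bromide | CC(C)(C)C(=O)OCC/C=C(C)/CC[P+](c1ccccc1)(c1ccccc1)c1ccccc1.[Br-] | intermediate
11 | (3E)-3-methyl-6-(pivaloyloxy)hex-3-en-1-ylidene(triphenyl)phosphorane | CC(C)(C)C(=O)OCC/C=C(C)/CC=P(c1ccccc1)(c1ccccc1)c1ccccc1 | intermediate
12 | (2E)-3-methyl-5-{(2R,3R)-3-methyl-3-[(1Z,4E)-4-methyl-7-(pivaloyloxy)hepta-1,4-dien-1-yl]oxiran-2-yl}pent-2-en-1-yl acetate | CC(=O)OC/C=C(C)/CC[C@H]1O[C@]1(C)/C=C\C/C(C)=C/CCOC(=O)C(C)(C)C | intermediate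
13 | (2E,7S,8Z,11E)-3,7,11-trimethyltetradeca-2,8,11-triene-1,7,14-triol | OC/C=C(C)/CCC[C@](C)(O)/C=C\C/C(C)=C/CCO | intermediate
14 | (2E,7S,8Z,11E)-7-hydroxy-3,7,11-trimethyltetradeca-2,8,11-trienedial | O=C/C=C(C)/CCC[C@](C)(O)/C=C\C/C(C)=C/CC=O | intermediate
15 | methyl acrylate | C=CC(=O)OC | starting material
16 | methyl (5E,8Z,10S,14E)-3,10-dihydroxy-6,10,14-trimethyl-2-methylidene-16-oxohexadeca-5,8,14-trienoate (C3 epimers) | O=C/C=C(C)/CCC[C@](C)(O)/C=C\C/C(C)=C/CC(O)C(=C)C(=O)OC | intermediate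
17 | methyl (5E,8Z,10S,14S)-3,10-dihydroxy-6,10,14-trimethyl-2-methylidene-16-oxohexadeca-5,8-dienoate (C3 epimers) | O=CC[C@@H](C)CCC[C@](C)(O)/C=C\C/C(C)=C/CC(O)C(=C)C(=O)OC | intermediate
18 | methyl (2Z,5E,8Z,10S,14S)-2-(chloromethyl)-10-hydroxy-6,10,14-trimethyl-16-oxohexadeca-2,5,8-trienoate | O=CC[C@@H](C)CCC[C@](C)(O)/C=C\C/C(C)=C/C/C=C(\CCl)C(=O)OC | intermediate
19 | methyl (2Z,5E,8Z,10S,14S,15R)-15-(anilinooxy)-2-(chloromethyl)-10-hydroxy-6,10,14-trimethyl-16-oxohexadeca-2,5,8-trienoate | O=C[C@H](ONc1ccccc1)[C@@H](C)CCC[C@](C)(O)/C=C\C/C(C)=C/C/C=C(\CCl)C(=O)OC | intermediate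
20 | methyl 2-[(1S,2R,3R,4S,8S,9Z,12E)-3-(anilinooxy)-2,8-dihydroxy-4,8,12-trimethylcyclotetradeca-9,12-dien-1-yl]prop-2-enoate | COC(=O)C(=C)[C@@H]1C/C=C(C)/C\C=C/[C@@](C)(O)CCC[C@H](C)[C@@H](ONc2ccccc2)[C@@H]1O | intermediate
21 | (1S,3E,6Z,8S,12S,13R,14R)-13-(anilinooxy)-8-hydroxycembra-3,6,15(17)-trien-16,14-olide | C=C1C(=O)O[C@H]2[C@H](ONc3ccccc3)[C@@H](C)CCC[C@](C)(O)/C=C\C/C(C)=C/C[C@@H]12 | intermediate
22 | (1S,3E,6Z,8S,12S,13R,14R)-8,13-dihydroxycembra-3,6,15(17)-trien-16,14-olide | C=C1C(=O)O[C@H]2[C@H](O)[C@@H](C)CCC[C@](C)(O)/C=C\C/C(C)=C/C[C@@H]12 | intermediate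
23 | (1S,3R,4R,6Z,8S,12S,13R,14R)-3,4-epoxy-8,13-dihydroxycembra-6,15(17)-dien-16,14-olide (CNP0304380.1) | C=C1C(=O)O[C@H]2[C@H](O)[C@@H](C)CCC[C@](C)(O)/C=C\C[C@@]3(C)O[C@@H]3C[C@@H]12 | target

**Step count and risk**
Total steps: 14. Longest linear sequence: 12 (steps 3–14, from 4; the geranyl acetate branch is 10).

Steps most likely to fail:

Step 13 (the proposed new step). The allylic chloride may alkylate proline, the anilinooxy group may not chelate indium as a free hydroxyl does, and a 14-ring Barbier closure at high dilution is slow. The fallback uses known chemistry, sets out from 18 and comes back at 22. L-Proline/PhNO followed by NaBH4 at −20 °C gives the anilinooxy alcohol F2. CuSO4·5H2O in MeOH cleaves the N–O bond to the 1,2-diol F3. TEMPO/PhI(OAc)2 oxidises only the primary alcohol to the free α-hydroxy aldehyde F4. Indium/NaI in THF–water at high dilution (aqueous Barbier of a free α-hydroxy aldehyde, the best-precedented chelation case) closes the ring to the macrocyclic trihydroxy ester F5, and PPTS lactonises it to 22.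

Step 10. The β,γ-unsaturated aldehyde may isomerise or self-condense under DABCO before the slow Baylis–Hillman reaction is complete. The fallback sets out from 14 and comes back at 16. The lithium enolate of methyl 3-(phenylselanyl)propanoate (LDA, THF, −78 °C, 2.1 equiv to cover the free hydroxyl) adds kinetically to the saturated aldehyde to give the seleno aldol F1. H2O2/pyridine at 0 °C then gives 16 by selenoxide syn-elimination.

Step 14. The macrocycle may override reagent control and give the wrong oxirane face, or the lactone may suffer at pH 10. The fallback sets out from 16 and comes back at 23, placing the epoxidation on the open chain where the Shi ketone alone decides the face. The same Shi conditions on 16 give the epoxy enal F6. The conditions of step 11 give the epoxy aldehyde F7 and those of step 12 the epoxy allylic chloride F8. The protocol of step 13, with CuSO4·5H2O/MeOH in place of Zn/AcOH to spare the oxirane, then runs through the epoxy α-anilinooxy aldehyde F9, the epoxy macrocyclic hydroxy ester F10 and the anilinooxy epoxy lactone F11 to 23.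

**Further compounds**
F1 | step 10 | methyl (5E,8Z,10S,14E)-3,10-dihydroxy-6,10,14-trimethyl-16-oxo-2-[(phenylselanyl)methyl]hexadeca-5,8,14-trienoate (mixture at C2/C3) | O=C/C=C(C)/CCC[C@](C)(O)/C=C\C/C(C)=C/CC(O)C(C[Se]c1ccccc1)C(=O)OC
F2 | step 13 | methyl (2Z,5E,8Z,10S,14S,15R)-15-(anilinooxy)-2-(chloromethyl)-10,16-dihydroxy-6,10,14-trimethylhexadeca-2,5,8-trienoate | OC[C@H](ONc1ccccc1)[C@@H](C)CCC[C@](C)(O)/C=C\C/C(C)=C/C/C=C(\CCl)C(=O)OC
F3 | step 13 | methyl (2Z,5E,8Z,10S,14S,15R)-2-(chloromethyl)-10,15,16-trihydroxy-6,10,14-trimethylhexadeca-2,5,8-trienoate | OC[C@H](O)[C@@H](C)CCC[C@](C)(O)/C=C\C/C(C)=C/C/C=C(\CCl)C(=O)OC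
F4 | step 13 | methyl (2Z,5E,8Z,10S,14S,15R)-2-(chloromethyl)-10,15-dihydroxy-6,10,14-trimethyl-16-oxohexadeca-2,5,8-trienoate | O=C[C@H](O)[C@@H](C)CCC[C@](C)(O)/C=C\C/C(C)=C/C/C=C(\CCl)C(=O)OC
F5 | step 13 | methyl 2-[(1S,2R,3R,4S,8S,9Z,12E)-2,3,8-trihydroxy-4,8,12-trimethylcyclotetradeca-9,12-dien-1-yl]prop-2-enoate | COC(=O)C(=C)[C@@H]1C/C=C(C)/C\C=C/[C@@](C)(O)CCC[C@H](C)[C@@H](O)[C@@H]1O
F6 | step 14 | methyl (5R,6R,8Z,10S,14E)-5,6-epoxy-3,10-dihydroxy-6,10,14-trimethyl-2-methylidene-16-oxohexadeca-8,14-dienoate (C3 epimers) | O=C/C=C(C)/CCC[C@](C)(O)/C=C\C[C@@]1(C)O[C@@H]1CC(O)C(=C)C(=O)OC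
F7 | step 14 | methyl (5R,6R,8Z,10S,14S)-5,6-epoxy-3,10-dihydroxy-6,10,14-trimethyl-2-methylidene-16-oxohexadec-8-enoate (C3 epimers) | O=CC[C@@H](C)CCC[C@](C)(O)/C=C\C[C@@]1(C)O[C@@H]1CC(O)C(=C)C(=O)OC
F8 | step 14 | methyl (2Z,5R,6R,8Z,10S,14S)-2-(chloromethyl)-5,6-epoxy-10-hydroxy-6,10,14-trimethyl-16-oxohexadeca-2,8-dienoate | O=CC[C@@H](C)CCC[C@](C)(O)/C=C\C[C@@]1(C)O[C@@H]1C/C=C(\CCl)C(=O)OC
F9 | step 14 | methyl (2Z,5R,6R,8Z,10S,14S,15R)-15-(anilinooxy)-2-(chloromethyl)-5,6-epoxy-10-hydroxy-6,10,14-trimethyl-16-oxohexadeca-2,8-dienoate | O=C[C@H](ONc1ccccc1)[C@@H](C)CCC[C@](C)(O)/C=C\C[C@@]2(C)O[C@@H]2C/C=C(\CCl)C(=O)OC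
F10 | step 14 | methyl 2-[(1S,2R,3R,4S,8S,9Z,12R,13R)-3-(anilinooxy)-12,13-epoxy-2,8-dihydroxy-4,8,12-trimethylcyclotetradec-9-en-1-yl]prop-2-enoate | COC(=O)C(=C)[C@@H]1C[C@H]2O[C@]2(C)C\C=C/[C@@](C)(O)CCC[C@H](C)[C@@H](ONc3ccccc3)[C@@H]1O
F11 | step 14 | (1S,3R,4R,6Z,8S,12S,13R,14R)-13-(anilinooxy)-3,4-epoxy-8-hydroxycembra-6,15(17)-dien-16,14-olide | C=C1C(=O)O[C@H]2[C@H](ONc3ccccc3)[C@@H](C)CCC[C@](C)(O)/C=C\C[C@@]4(C)O[C@@H]4C[C@@H]12
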